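If dissolved [starting material] holds still while solid substrate feeds it, the rate of a flask hangs on the catalyst charged, and the choice for the epsilon flask becomes simple: leave it at 15 mM of free catalyst until 4.0 min, or change the charge.

| setting | epsilon | delta | flask |
|---|---|---|---|
| solid substrate | 0.30 M | 0.30 M | 0.30 M |
| coupling partner | 0.33 M | 0.33 M | 0.330 M |
| free catalyst | 15 mM | 7.5 mM | 15 mM |
| remark | the very flask that is asked about, followed so far | run made earlier |  |
| time |  |  | 4.0 min |

- epsilon (time / s: product / %, starting material / %): 10.0: 0.1, 14.8; 20.0: 0.5, 20.6
- delta (time / min: product / %, starting material / %): 0.250: 0.8, 19.1; 0.500: 0, 24.2; 1.33: 3.4, 24.4; 3.00: 9.9, 25.5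

(readings scatter by 0.5 percentage points)

- how much product there is at 4.0 min, in percent of the solid substrate charged
- concentration of starting material in solution at 4.0 min, in percent of saturation

- given per volume of solution although it is solid: solid substrate
- on the list of suspects stand: starting material + free catalyst -> catalyst intermediate A; coupling partner + catalyst intermediate A <-> catalyst intermediate B; catalyst intermediate B <-> by-product + catalyst intermediate C; catalyst intermediate C -> free catalyst + product; solid substrate <-> starting material
- at the start none of the solid substrate is in solution
- starting material means what is dissolved; the solid is not counted in it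

In the delta run, starting material stands at 24.2% at 0.500 min and 25.5% at 3.00 min while product climbs, so solid substrate is replacing what the catalyst takes. Delta's last two readings give 1.56 min⁻¹: this is the charged-catalyst turnover rate, product made per minute per catalyst charged. Its straight line runs back to a lag of 0.456 min. Epsilon's two readings give a dissolving constant of 5.62 min⁻¹, so at 15 mM the demand holds [starting material] about 5.43% below saturation. The rate is then pseudo-first-order in catalyst, and epsilon is left as charged. This reckoning gives 27.6% of product and 94.6% of saturation.

The forecast says 26% (20% to 30%) and 94.5% (91% to 97.5%), lower on product than this reckoning: “The coupling partner falls by about 25% by then, and by-product reversibility may also slow things, so I trim this to about 26%.”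

The flask gives 23.2% and 95.9%, inside both ranges.

    starting material + free catalyst → catalyst intermediate A (k = 45.0 L mol⁻¹ min⁻¹)
    coupling partner + catalyst intermediate A ⇌ catalyst intermediate B (K = 3.70 L mol⁻¹, k = 53.0 L mol⁻¹ min⁻¹)
    catalyst intermediate B ⇌ by-product + catalyst intermediate C (K = 0.0650 M, k = 7.30 min⁻¹)
    catalyst intermediate C → free catalyst + product (k = 15.0 min⁻¹)
    solid substrate ⇌ starting material, rate k5*(cs5 - [starting material]) while solid is left; crystals form when [starting material] > cs5 (solubility = 0.0750 M, k = 5.70 min⁻¹)

At 4.00 min, starting material has a half-life of 2.9 min by its step with free catalyst, against 0.122 min for refilling from the solid. Solid substrate still stands at 49.6%, and the flask's turnover rate after the lag averages 1.31 min⁻¹, below delta's 1.56 min⁻¹. With the other charges and the time held, the product at 4.0 min moves by 5 points at 0.247 M or 0.383 M of solid substrate. For the neighbour with 0.0090 M of free catalyst, 1.56 min⁻¹ and the lag give 16.6%; that flask gives 14.8%.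

The readings come from a simulation with constants of no real substance; noise was put on by code.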